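## Structural features

The target 12 is a monocyclic 1H-pyrrole with a methyl ester on C2 and an unbranched, saturated C23 chain on the neighbouring C3. C4, C5 and N1 carry only hydrogen. There is no stereocentre and no second ring, so the problem is regiochemical and practical. The 2,3-pattern cannot be reached by substituting a pyrrole-2-carboxylate, whose electrophilic chemistry goes to C4 and C5, so the ring has to be built with the C3 substituent already in place. The fragile points are the electron-rich ring (sensitive to oxidants and strong acid, though tempered by the ester), the free N–H, and the methyl ester, which must not be saponified. The chain adds no reactivity but makes every intermediate that carries it waxy, poorly soluble in polar media and hard to purify, which argues for attaching it late. The key step exploits the plain polymethylene nature of the chain: the bond between its second and third carbon (counted from ring carbon C3) joins two CH2 groups. It can therefore be made from a 2-(pyrrol-3-yl)ethyl radical and a henicosyl radical, each released from a primary carboxylic acid, and 2 + 21 carbons give the required 23.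

## Logic of the disconnections

12 ⇒ 11. No skeletal bond is cut; the N1–H of 12 is exchanged for an N1–S bond to a p-tolylsulfonyl group. This is needed because the preceding anodic step requires an electron-poor ring without a free N–H. Nothing is gained in size, but the cut below becomes possible. The forward step must break N–S without touching the methyl ester, which a reductive cleavage does.

11 ⇒ 9 + 10. The bond between chain carbons 2 and 3 is cut. Both fragments then end in a primary carboxyl group; one of them, 10, is a bulk fatty acid, and the ring-side radical centre sits two CH2 groups from the ring, so it is neither ring-conjugated nor heteroatom-substituted. The gain is large: the whole C21 portion of the chain is kept out of the route until the penultimate step. The atom count (2 + 21 = 23) and the 2-ester/3-chain pattern were checked on both sides of this step and need no correction. The skeleton of 9 is kept, with three safeguards added: a partly neutralised, weakly acidic electrolyte, a hydrocarbon co-solvent for the lipids, and termination before the medium turns basic, because the N–S bond is base-labile. The forward step must oxidise carboxylate in preference to the heteroaromatic ring and must favour cross-combination, which an excess of 10 provides.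

9 ⇒ 8. The O–C bond of a tert-butyl ester is cut (functional-group level). The two carboxyl functions must be told apart, one staying a methyl ester and the other becoming the free acid for the electrolysis. The demand is an acidolysis that leaves the methyl ester and the N–S bond alone; both are stable to anhydrous acid.

8 ⇒ 7. The N1–S bond is cut. The sulfonyl group is introduced after ring formation because the annulation delivers the N–H pyrrole. The forward step needs full deprotonation of an N–H flanked by the C2 ester, followed by sulfonylation.

7 ⇒ 4 + 5 (through 6). The ring bonds C2–C3 and C4–C5 are cut. N1, C2 with its ester and C5 then come from 5, while C3 with its side chain and C4 come from the two alkene carbons of 6. The 3-substituted, 4,5-unsubstituted pattern follows from the polarity of the conjugate addition and cannot come out otherwise. The gain is one operation from two acyclic pieces to the complete ring. The demand is that base-sensitive 6 is generated in the flask from 4 and trapped at once.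

4 ⇒ 3 ⇒ 1 + 2. First the acetate C–O bond is cut, then the C4–C5 bond of the pentanoate (the future ring bond C3–C4). This nitroaldol retron leads to two commercial compounds. The forward step needs a mild base so that enolisable 1 does not self-condense and the new alkoxide does not close onto the ester; the tert-butyl ester helps by its bulk.

## Other disconnections considered

Alternative 1: The ring is cut at N1–C5 and C2–C3, leading to methyl N-tosylglycinate A1 and the vinyl ketone hexacos-1-en-3-one A2.
- Forward key step: a base (DBU or KOtBu) would trigger aza-Michael addition of the sulfonamide nitrogen of A1 to the terminal alkene carbon of A2, then aldol closure of the glycinate enolate onto the ketone. This gives the 3-hydroxypyrrolidine A3 as a diastereomer mixture. Dehydration (POCl3, pyridine) and base-induced loss of p-toluenesulfinate would aromatise the ring to 12.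
- In favour: the ketone carbon can only become C3. The sulfonyl group is both activator and leaving group, so no separate deprotection is needed. The chain arrives as one acyl unit from tetracosanoic acid A4 (Weinreb amide, then CH2=CHMgBr). No electrochemical equipment is required.
- Against: A2 is a polymerisation-prone enone and a C26 wax. Every intermediate carries the chain. Dehydration of the tertiary alcohol of A3 can give alkene regioisomers that may not all aromatise cleanly. A4 is dearer than 10.
- Comparison: on step count this alternative is the better one (about five operations from A4 against seven). On regiocontrol it is the equal of the chosen plan. Its polar mechanism has no statistical ceiling, which is also in its favour. The chosen plan keeps small, polar intermediates up to the coupling, confines lipid handling to the last two steps, and lets the chain length be varied at the end by changing the fatty acid.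

Alternative 2: The pyrrole is traced back to a pyridazine from which one nitrogen is later excised.
- Forward key step: inverse-electron-demand [4+2] cycloaddition of dimethyl 1,2,4,5-tetrazine-3,6-dicarboxylate A5 with pentacos-1-yne A6 (or an enol ether surrogate) and loss of N2 would give the pyridazine A7. Zn dust in AcOH should then cleave the N–N bond reductively, and reclosure with loss of ammonia should give the pyrrole-2,5-diester A8.
- In favour: A5 is symmetrical, so the cycloaddition has no regiochemical issue. Both ring transformations are robust, and the position of the chain is fixed with certainty.
- Against: A8 has an ester on C5 that 12 lacks. Selective saponification of the less hindered C5 ester and decarboxylation must follow, two further steps with a selectivity risk. A5 is a nitrogen-rich reagent that is awkward to prepare. A6 is an unactivated, sluggish dienophile and not a stock compound.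
- Comparison: in regiochemical certainty it is the equal of the chosen plan. Avoiding a statistical coupling is a point in its favour. In atom and step economy it is weaker, because a carboxyl group is built in and removed, A5 and A6 must be prepared, and the chain is carried through four steps.

Alternative 3: The C3=C4 bond is cut, leading to the acyclic diene A9, an N-allyl-N-tosyl α-amino ester whose 1,1-disubstituted alkene bears the chain.
- Forward key step: ring-closing metathesis with a ruthenium alkylidene (second-generation Grubbs catalyst, RuCl2(H2IMes)(PCy3)(=CHPh)) would expel ethylene and give the 3-pyrroline A10. Base (DBU or KOtBu) should then eliminate p-toluenesulfinate and tautomerise the ring to 12.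
- In favour: the ring closure is catalytic. Five-membered N-sulfonyl diene metathesis is dependable. Aromatisation and N-deprotection happen in one operation.
- Against: A9 is costly to assemble (addition of a chain-bearing 1-substituted vinyl metal reagent to an N-sulfonyl imino ester, then N-allylation). Its β,γ-alkene can move into conjugation with the ester under basic allylation. The 1,1-disubstituted alkene slows the metathesis. The chain is present from the first step.
- Comparison: after the key step both plans need one step, so they are equal there. The ring-forming step is cleaner than a mixed electrolysis with excess 10, a point in its favour. Overall it is judged longer, because A9 needs several steps of its own, and it shares with alternative 1 the lipid-like intermediates throughout.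

Key step: step 6

Remark on the chemistry: 3 and 4 are carried as racemates, because their single stereocentre becomes the sp2 ring carbon C3 in step 3; 12 has no stereocentre.

## Route

Step 1
Reactants: 1 tert-butyl 4-oxobutanoate; 2 nitromethane
Product: 3 tert-butyl 4-hydroxy-5-nitropentanoate (racemic)
Conditions: MeNO2 (5 equiv.), TMG (0.1 equiv.), THF, 0 °C; AcOH quench
Reagents that add atoms: none
Why: Henry (nitroaldol) addition of the nitronate of 2 to the aldehyde; excess 2 suppresses double addition, and a catalytic guanidine base at 0 °C keeps aldol self-condensation and closure of the alkoxide onto the bulky tert-butyl ester slow. The new carbinol centre forms without control and is erased in step 3.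

Step 2
Reactants: 3 tert-butyl 4-hydroxy-5-nitropentanoate (racemic)
Product: 4 tert-butyl 4-acetoxy-5-nitropentanoate (racemic)
Conditions: Ac2O (1.2 equiv.), DMAP (5 mol%), CH2Cl2, 0 °C to rt
Reagents that add atoms: acetic anhydride, CC(=O)OC(C)=O
Why: DMAP-catalysed O-acetylation of the secondary alcohol without a stoichiometric amine, so that retro-Henry cleavage and premature elimination stay minor; any 6 formed here is in any case the intermediate of step 3.

Step 3
Reactants: 4 tert-butyl 4-acetoxy-5-nitropentanoate (racemic); 5 methyl isocyanoacetate
Product: 7 methyl 3-(3-tert-butoxy-3-oxopropyl)-1H-pyrrole-2-carboxylate, via tert-butyl (E)-5-nitropent-4-enoate 6 (not isolated)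
Conditions: 5 (1.05 equiv.), DBU (2.2 equiv.), THF, 0 °C to rt
Reagents that add atoms: none
Why: Barton–Zard pyrrole synthesis: E1cB loss of acetate gives 6, the anion of 5 adds to the alkene carbon remote from the nitro group, the nitronate closes onto the isocyanide carbon, and loss of nitrite followed by tautomerisation aromatises the ring. The side chain therefore ends on C3 next to the ester, and C4 and C5 carry hydrogen.

Step 4
Reactants: 7 methyl 3-(3-tert-butoxy-3-oxopropyl)-1H-pyrrole-2-carboxylate
Product: 8 methyl 3-(3-tert-butoxy-3-oxopropyl)-1-tosyl-1H-pyrrole-2-carboxylate
Conditions: NaH (1.2 equiv.), THF, 0 °C; then TsCl (1.2 equiv.), 0 °C to rt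
Reagents that add atoms: p-toluenesulfonyl chloride, Cc1ccc(cc1)S(=O)(=O)Cl
Why: N-sulfonylation of the sodium pyrrolide; the N–H, acidified by the C2 ester, is removed selectively because the ester α-positions are far less acidic, and the hard sulfonyl chloride reacts at nitrogen.

Step 5
Reactants: 8 methyl 3-(3-tert-butoxy-3-oxopropyl)-1-tosyl-1H-pyrrole-2-carboxylate
Product: 9 3-[2-(methoxycarbonyl)-1-tosyl-1H-pyrrol-3-yl]propanoic acid
Conditions: TFA/CH2Cl2 1:3, 0 °C to rt
Reagents that add atoms: none
Why: Acidolysis of the tert-butyl ester through the tert-butyl cation; the methyl ester and the N-sulfonyl group are inert to anhydrous acid, and the electron-poor ring should resist tert-butylation.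

Step 6
Reactants: 9 3-[2-(methoxycarbonyl)-1-tosyl-1H-pyrrol-3-yl]propanoic acid; 10 docosanoic acid (6 equiv.)
Product: 11 methyl 1-tosyl-3-tricosyl-1H-pyrrole-2-carboxylate
Conditions: Pt foil anode, Pt cathode, undivided cell, constant current (ca. 0.25 A cm−2), NaOMe (0.1 equiv. per mol of total acid), MeOH/hexane 3:1, 45 °C, stopped before the electrolyte turns basic
Reagents that add atoms: none
Why: At a smooth Pt anode at high current density the two carboxylates are adsorbed and oxidised by one electron each, the acyloxy radicals lose CO2 at the surface, and the resulting 2-(pyrrol-3-yl)ethyl and henicosyl radicals combine to form the bond between chain carbons 2 and 3 (mixed Kolbe electrolysis, an anodic decarboxylative radical–radical coupling). The closest known reaction type is the cross-Kolbe coupling of a functionalised acid with an excess of a plain fatty acid, as used for long-chain esters and pheromone skeletons. No ring is closed and no stereocentre is formed. Three selectivities are needed. Carboxylate oxidation must win over oxidation of the heteroaromatic ring: the N-sulfonyl group and the C2 ester lower the electron density of the ring, and the carboxylate layer that forms on Pt in a weakly acidic medium shields other groups from the electrode. Cross-combination must win over dimerisation of the ring-side radical: the sixfold excess of 10 makes nearly every partner at the surface a henicosyl radical, and the resulting dotetracontane is non-polar and should be removable by elution from silica with hexane. Radical combination must win over further oxidation to a cation: both radicals are primary and unstabilised, the ring-side one is separated from the electron-poor ring by two CH2 groups, and Pt is used in place of carbon. The N–S bond should persist because the cathode discharges protons of the free acids and does not build up methoxide as long as acid remains.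

Step 7
Reactants: 11 methyl 1-tosyl-3-tricosyl-1H-pyrrole-2-carboxylate
Product: 12 methyl 3-tricosyl-1H-pyrrole-2-carboxylate
Conditions: Mg turnings (10 equiv.), MeOH/THF 2:1, rt, ultrasound; aq. NH4Cl
Reagents that add atoms: none
Why: Dissolving-metal desulfonylation: electron transfer from Mg to the arenesulfonyl group cleaves the N–S bond to the ester-stabilised pyrrolide and p-toluenesulfinate, and methanol protonates the nitrogen. The methyl ester is unchanged in methanol, and neither the aromatic ring nor the alkyl chain is reducible under these conditions.

## Compound list

1 | tert-butyl 4-oxobutanoate | CC(C)(C)OC(=O)CCC=O | starting material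
2 | nitromethane | C[N+](=O)[O-] | starting material
3 | tert-butyl 4-hydroxy-5-nitropentanoate (racemic) | CC(C)(C)OC(=O)CCC(O)C[N+](=O)[O-] | intermediate
4 | tert-butyl 4-acetoxy-5-nitropentanoate (racemic) | CC(C)(C)OC(=O)CCC(OC(C)=O)C[N+](=O)[O-] | intermediate
5 | methyl isocyanoacetate | [C-]#[N+]CC(=O)OC | starting material
6 | tert-butyl (E)-5-nitropent-4-enoate | CC(C)(C)OC(=O)CC/C=C/[N+](=O)[O-] | intermediate (formed in the flask, not isolated)
7 | methyl 3-(3-tert-butoxy-3-oxopropyl)-1H-pyrrole-2-carboxylate | COC(=O)c1[nH]ccc1CCC(=O)OC(C)(C)C | intermediate
8 | methyl 3-(3-tert-butoxy-3-oxopropyl)-1-tosyl-1H-pyrrole-2-carboxylate | COC(=O)c1c(CCC(=O)OC(C)(C)C)ccn1S(=O)(=O)c1ccc(C)cc1 | intermediate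
9 | 3-[2-(methoxycarbonyl)-1-tosyl-1H-pyrrol-3-yl]propanoic acid | COC(=O)c1c(CCC(=O)O)ccn1S(=O)(=O)c1ccc(C)cc1 | intermediate
10 | docosanoic acid | CCCCCCCCCCCCCCCCCCCCCC(=O)O | starting material
11 | methyl 1-tosyl-3-tricosyl-1H-pyrrole-2-carboxylate | CCCCCCCCCCCCCCCCCCCCCCCc1ccn(S(=O)(=O)c2ccc(C)cc2)c1C(=O)OC | intermediate
12 | methyl 3-tricosyl-1H-pyrrole-2-carboxylate | CCCCCCCCCCCCCCCCCCCCCCCc1cc[nH]c1C(=O)OC | target

## Step count and risk

Total step count: 7. Longest linear sequence: 7 steps (1 to 12); 2, 5 and 10 enter as purchased reactants.

Step 6 (key step).
- Most likely failure: the ring-side acid is consumed by paths other than cross-combination. These are further oxidation of its radical to a cation, anodic attack on the heteroaromatic or tolyl unit, and passivation of the Pt surface by a waxy hydrocarbon film that shifts the electrode potential. The cross product would then be a minor part of the statistical mixture.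
- Fallback (non-electrochemical, same bond): it sets out from 9. Esterification with N-hydroxyphthalimide (DIC, cat. DMAP, CH2Cl2) should give the redox-active ester 1,3-dioxoisoindolin-2-yl 3-[2-(methoxycarbonyl)-1-tosyl-1H-pyrrol-3-yl]propanoate F1. Dihenicosylzinc F2 would be made from commercial 1-bromohenicosane through its Grignard reagent and ZnCl2 (0.5 equiv.). Nickel-catalysed decarboxylative alkyl–alkyl coupling of F1 with F2 (NiCl2·glyme, 4,4′-di-tert-butyl-2,2′-bipyridine, THF/DMF, rt) should join the same two CH2 groups and return to the route at 11.

Step 3.
- Most likely failure: base-induced oligomerisation of 6, or its deconjugation by γ-deprotonation, before the anion of 5 adds; self-condensation of 5 under the same base would compete.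
- Fallback (no nitroalkene): it sets out from 1. Addition of CH2=CHMgBr (THF, −78 °C) should give tert-butyl 4-hydroxyhex-5-enoate F3, and Dess–Martin oxidation should give the vinyl ketone tert-butyl 4-oxohex-5-enoate F4. Kenner annulation of F4 with commercial methyl N-tosylglycinate (listed as A1) under DBU should give tert-butyl 3-[3-hydroxy-2-(methoxycarbonyl)-1-tosylpyrrolidin-3-yl]propanoate F5. Dehydration (POCl3, pyridine) should give tert-butyl 3-[2-(methoxycarbonyl)-1-tosyl-2,5-dihydro-1H-pyrrol-3-yl]propanoate F6. DBU-induced loss of p-toluenesulfinate with tautomerisation returns to the route at 7.

Step 1.
- Most likely failure: aldol self-condensation of the enolisable aldehyde, closure of the intermediate alkoxide onto the ester, and reversal of the addition on work-up.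
- Fallback (no nitroaldol): it sets out from 1. Wittig methylenation (Ph3P=CH2 from the phosphonium bromide and KOtBu, THF, 0 °C) should give tert-butyl pent-4-enoate F7. Radical nitration of the terminal alkene (AgNO2, TEMPO, 4 Å molecular sieves, ClCH2CH2Cl, 70 °C) should give the (E)-nitroalkene. The route is rejoined at 6, now isolated and taken into step 3 in place of 4 with one equivalent less of DBU.

Step 7.
- Most likely failure: incomplete N–S cleavage, because the waxy substrate dissolves poorly in the methanol-rich medium that Mg needs and the metal surface passivates.
- Fallback (nucleophilic instead of electron-transfer cleavage): it sets out from 11. Fluoride attack at sulfur (Bu4NF, THF, reflux) should release the pyrrolide in a solvent that dissolves the lipid well, and the route is rejoined at 12. No new compound arises on the way.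

## Further compounds

F1 | step 6 | 1,3-dioxoisoindolin-2-yl 3-[2-(methoxycarbonyl)-1-tosyl-1H-pyrrol-3-yl]propanoate | COC(=O)c1c(CCC(=O)ON2C(=O)c3ccccc3C2=O)ccn1S(=O)(=O)c1ccc(C)cc1
F2 | step 6 | dihenicosylzinc | CCCCCCCCCCCCCCCCCCCCC[Zn]CCCCCCCCCCCCCCCCCCCCC
F3 | step 3 | tert-butyl 4-hydroxyhex-5-enoate (racemic) | CC(C)(C)OC(=O)CCC(O)C=C
F4 | step 3 | tert-butyl 4-oxohex-5-enoate | CC(C)(C)OC(=O)CCC(=O)C=C
F5 | step 3 | tert-butyl 3-[3-hydroxy-2-(methoxycarbonyl)-1-tosylpyrrolidin-3-yl]propanoate (racemic diastereomer mixture) | COC(=O)C1N(S(=O)(=O)c2ccc(C)cc2)CCC1(O)CCC(=O)OC(C)(C)C
F6 | step 3 | tert-butyl 3-[2-(methoxycarbonyl)-1-tosyl-2,5-dihydro-1H-pyrrol-3-yl]propanoate (racemic) | COC(=O)C1N(S(=O)(=O)c2ccc(C)cc2)CC=C1CCC(=O)OC(C)(C)C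
F7 | step 1 | tert-butyl pent-4-enoate | CC(C)(C)OC(=O)CCC=C
F0 | step 7 | none | none
A1 | alternative 1 | methyl N-tosylglycinate | COC(=O)CNS(=O)(=O)c1ccc(C)cc1
A2 | alternative 1 | hexacos-1-en-3-one | C=CC(=O)CCCCCCCCCCCCCCCCCCCCCCC
A3 | alternative 1 | methyl 3-hydroxy-1-tosyl-3-tricosylpyrrolidine-2-carboxylate (racemic diastereomer mixture) | COC(=O)C1N(S(=O)(=O)c2ccc(C)cc2)CCC1(O)CCCCCCCCCCCCCCCCCCCCCCC
A4 | alternative 1 | tetracosanoic acid | CCCCCCCCCCCCCCCCCCCCCCCC(=O)O
A5 | alternative 2 | dimethyl 1,2,4,5-tetrazine-3,6-dicarboxylate | COC(=O)c1nnc(nn1)C(=O)OC
A6 | alternative 2 | pentacos-1-yne | C#CCCCCCCCCCCCCCCCCCCCCCCC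
A7 | alternative 2 | dimethyl 4-tricosylpyridazine-3,6-dicarboxylate | COC(=O)c1cc(CCCCCCCCCCCCCCCCCCCCCCC)c(C(=O)OC)nn1
A8 | alternative 2 | dimethyl 3-tricosyl-1H-pyrrole-2,5-dicarboxylate | COC(=O)c1cc(CCCCCCCCCCCCCCCCCCCCCCC)c(C(=O)OC)[nH]1
A9 | alternative 3 | methyl 3-methylidene-2-[N-(prop-2-en-1-yl)-4-methylbenzenesulfonamido]hexacosanoate (racemic) | COC(=O)C(N(CC=C)S(=O)(=O)c1ccc(C)cc1)C(=C)CCCCCCCCCCCCCCCCCCCCCCC
A10 | alternative 3 | methyl 1-tosyl-3-tricosyl-2,5-dihydro-1H-pyrrole-2-carboxylate (racemic) | COC(=O)C1N(S(=O)(=O)c2ccc(C)cc2)CC=C1CCCCCCCCCCCCCCCCCCCCCCC
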